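The target is a depside of two 2,4-dioxygenated 6-propylbenzoates: ring A is the acyl unit, ring B the phenol unit. In each ring C1 carries the carboxyl carbon, C2 and C4 carry oxygen and C6 carries propyl; a cyclohexane-2,4-dione with an ester at C1 and propyl at C6 is the same ring two hydrogens richer. That dione is assembled in one pot from methyl acetoacetate and methyl (E)-hex-2-enoate: conjugate addition forms C1–C6, Claisen closure forms C3–C4. Dehydrogenation gives methyl divarate, which serves twice, as the ring B phenol and, after benzylation and saponification, as the ring A acid. O4 acylation, O2 methylation and hydrogenolysis finish.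

Key step: step 1

Remark: the target is achiral; 4 and 5 are drawn as diketo tautomers although they should be largely enolized, and their stereocentres are racemic and are erased in step 2.

Step 1
Reactants: 1 methyl acetoacetate; 2 methyl (E)-hex-2-enoate
Product: 4 racemic methyl trans-2,4-dioxo-6-propylcyclohexane-1-carboxylate, via Michael adduct 3 (not isolated)
Conditions: NaOMe (1.1 equiv), MeOH, reflux; then aq. HCl, 0 °C
Reagents that add atoms: none
Why: Methoxide deprotonates 1 at its doubly activated C2, which adds to the β-carbon of 2 (Michael addition, new C1–C6 bond) to give 3; proton exchange then makes the less stable enolate at the acetyl methyl available, and this carbon attacks the ester carbonyl that came from 2 and expels methoxide (Claisen condensation, new C3–C4 bond). The closest known reaction type is the alkoxide-mediated Michael–Claisen annulation of acetoacetates with 2-alkenoates that gives dihydroresorcylates. The ring closes in the 6-exo-trig mode, the attacked carbonyl π-bond lying outside the new ring. C6 is formed without control and is racemic, while C1 stays epimerizable through the β-keto ester enol, so equilibration should place ester and propyl trans (both equatorial). The step needs regioselectivity: the large acidity gap between C2 and the methyl group sends the intermolecular addition through C2, only the methyl carbon can reach the distal ester through a six-membered transition state, and deprotonation of the product to the delocalized cyclic 1,3-dione enolate should pull every reversible equilibrium toward 4. Pairing NaOMe with two methyl esters makes any ester exchange degenerate.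

Step 2
Reactants: 4 racemic methyl trans-2,4-dioxo-6-propylcyclohexane-1-carboxylate
Product: 6 methyl 2,4-dihydroxy-6-propylbenzoate, via 3-bromo dione 5 (not isolated)
Conditions: Br2 (1.0 equiv), DMF, 0 °C → 80 °C
Reagents that add atoms: none
Why: Electrophilic bromination of the enolized 1,3-dione at C3 gives 5, which in warm DMF should lose HBr and tautomerize to the resorcinol (the known bromination–dehydrobromination aromatization of dihydroresorcylates), the temperature being capped so that the methyl ester is not cleaved and decarboxylated.

Step 3
Reactants: 6 methyl 2,4-dihydroxy-6-propylbenzoate (the portion destined for ring A)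
Product: 7 methyl 2,4-bis(benzyloxy)-6-propylbenzoate
Conditions: BnBr (2.4 equiv), K2CO3 (3 equiv), DMF, 70 °C
Reagents that add atoms: benzyl bromide, BrCc1ccccc1
Why: Double Williamson etherification, in which the free 4-OH should react first and the hydrogen-bonded 2-OH follow with excess reagent in warm DMF, while the flanked methyl ester is inert to carbonate.

Step 4
Reactants: 7 methyl 2,4-bis(benzyloxy)-6-propylbenzoate
Product: 8 2,4-bis(benzyloxy)-6-propylbenzoic acid
Conditions: KOH (5 equiv), DMSO–H2O, 100 °C; then 1 M HCl, 0 °C
Reagents that add atoms: potassium hydroxide, [K+].[OH-]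
Why: Saponification by acyl–oxygen cleavage is slow for a benzoate with two ortho substituents, so poorly solvated hydroxide in hot aqueous DMSO is used; the benzyl ethers are stable to it and the electron-rich acid is liberated cold to avoid decarboxylation.

Step 5
Reactants: 8 2,4-bis(benzyloxy)-6-propylbenzoic acid; 6 methyl 2,4-dihydroxy-6-propylbenzoate
Product: 10 methyl 4-{[2,4-bis(benzyloxy)-6-propylbenzoyl]oxy}-2-hydroxy-6-propylbenzoate, via acid chloride 9 (not isolated)
Conditions: (COCl)2 (1.2 equiv), DMF (cat.), CH2Cl2, 0 °C → rt, evaporate; then 6 (1.0 equiv), Et3N (1.5 equiv), DMAP (0.1 equiv), CH2Cl2, 0 °C → rt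
Reagents that add atoms: none
Why: Acid chloride formation through the chloroiminium catalyst followed by DMAP-catalysed esterification of a phenol should occur at O4 only, because the 2-OH of 6 is tied up in a six-membered hydrogen bond to the ester carbonyl and is shielded by that ester, whereas the 4-OH is free, more acidic and unhindered.

Step 6
Reactants: 10 methyl 4-{[2,4-bis(benzyloxy)-6-propylbenzoyl]oxy}-2-hydroxy-6-propylbenzoate
Product: 11 methyl 4-{[2,4-bis(benzyloxy)-6-propylbenzoyl]oxy}-2-methoxy-6-propylbenzoate
Conditions: MeI (3 equiv), K2CO3 (2 equiv), dry DMF, 40 °C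
Reagents that add atoms: methyl iodide, CI
Why: Williamson methylation of the only remaining acidic site; the aryl ester should survive anhydrous carbonate because its carbonyl is flanked by benzyloxy and propyl and because the benzylated ring A has no free ortho-hydroxyl to assist cleavage.

Step 7
Reactants: 11 methyl 4-{[2,4-bis(benzyloxy)-6-propylbenzoyl]oxy}-2-methoxy-6-propylbenzoate
Product: 12 methyl 4-[(2,4-dihydroxy-6-propylbenzoyl)oxy]-2-methoxy-6-propylbenzoate (CNP0177078.0)
Conditions: H2 (1 atm), 10% Pd/C, EtOAc, rt
Reagents that add atoms: none
Why: Catalytic hydrogenolysis of the two benzyl aryl ethers leaves both esters and the arenes untouched, and the non-nucleophilic solvent avoids alcoholysis of the depside link once the ring A ortho-hydroxyl is free.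

Compound list
1 | methyl acetoacetate | CC(=O)CC(=O)OC | starting material
2 | methyl (E)-hex-2-enoate | CCC/C=C/C(=O)OC | starting material
3 | dimethyl 2-acetyl-3-propylpentanedioate (racemic mixture of diastereomers, not isolated) | CCCC(CC(=O)OC)C(C(C)=O)C(=O)OC | intermediate
4 | methyl (1RS,6SR)-2,4-dioxo-6-propylcyclohexane-1-carboxylate (trans, racemic, one enantiomer drawn) | CCC[C@@H]1CC(=O)CC(=O)[C@H]1C(=O)OC | intermediate
5 | methyl 3-bromo-2,4-dioxo-6-propylcyclohexane-1-carboxylate (trans at C1/C6, C3 undefined, not isolated) | CCC[C@@H]1CC(=O)C(Br)C(=O)[C@H]1C(=O)OC | intermediate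
6 | methyl 2,4-dihydroxy-6-propylbenzoate | CCCc1cc(O)cc(O)c1C(=O)OC | intermediate
7 | methyl 2,4-bis(benzyloxy)-6-propylbenzoate | CCCc1cc(OCc2ccccc2)cc(OCc2ccccc2)c1C(=O)OC | intermediate
8 | 2,4-bis(benzyloxy)-6-propylbenzoic acid | CCCc1cc(OCc2ccccc2)cc(OCc2ccccc2)c1C(=O)O | intermediate
9 | 2,4-bis(benzyloxy)-6-propylbenzoyl chloride (not isolated) | CCCc1cc(OCc2ccccc2)cc(OCc2ccccc2)c1C(Cl)=O | intermediate
10 | methyl 4-{[2,4-bis(benzyloxy)-6-propylbenzoyl]oxy}-2-hydroxy-6-propylbenzoate | CCCc1cc(OCc2ccccc2)cc(OCc2ccccc2)c1C(=O)Oc1cc(CCC)c(C(=O)OC)c(O)c1 | intermediate
11 | methyl 4-{[2,4-bis(benzyloxy)-6-propylbenzoyl]oxy}-2-methoxy-6-propylbenzoate | CCCc1cc(OCc2ccccc2)cc(OCc2ccccc2)c1C(=O)Oc1cc(CCC)c(C(=O)OC)c(OC)c1 | intermediate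
12 | methyl 4-[(2,4-dihydroxy-6-propylbenzoyl)oxy]-2-methoxy-6-propylbenzoate | CCCc1cc(O)cc(O)c1C(=O)Oc1cc(CCC)c(C(=O)OC)c(OC)c1 | target

Total step count: 7. Longest linear sequence: 7 steps (steps 1 to 7; compound 6 enters both step 3 and step 5).

Steps most likely to fail

1. Step 1. Conjugate addition to the β-propyl enoate may be slow and reversible, so that methoxide-driven self-condensation of the acetoacetate or retro-Claisen deacetylation of the open-chain adduct outruns ring closure. The fallback exchanges the roles of donor and acceptor. It replaces 1 and 2 and therefore sets out from two other purchased compounds, not from a numbered one: dimethyl malonate F1 and (E)-hept-3-en-2-one F2. With NaOMe in MeOH at reflux the malonate should add to the enone β-carbon to give dimethyl 2-(2-oxoheptan-4-yl)propanedioate F3. The methyl ketone enolate of that adduct then closes onto one malonate ester in a Claisen condensation, and the fallback comes back to the route at 4.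

2. Step 2. The first resorcylate formed may be brominated on the ring faster than the remaining dione is brominated at C3, so that the oxidant is used up and conversion stalls; overheating would in addition cleave and decarboxylate the ester. The fallback makes the over-bromination deliberate. It sets out from 4: Br2 (3 equiv) in AcOH at rt should aromatize and brominate in one operation to give methyl 3,5-dibromo-2,4-dihydroxy-6-propylbenzoate F4. Hydrogenolysis of both carbon–bromine bonds (H2, 10% Pd/C, NaOAc, MeOH) then comes back to the route at 6.

3. Step 5. Acylation may occur at both hydroxyls, or acyl transfer from the doubly ortho-substituted acid chloride may be sluggish, giving mixtures of mono- and diesters. The fallback removes the choice between the hydroxyls before coupling. It sets out from 6: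
- Selective benzylation of the free hydroxyl (BnBr, 1.05 equiv, K2CO3, acetone, rt) should give methyl 4-(benzyloxy)-2-hydroxy-6-propylbenzoate F5.
- Methylation (MeI, K2CO3, DMF, 50 °C) should give methyl 4-(benzyloxy)-2-methoxy-6-propylbenzoate F6.
- Hydrogenolysis (H2, 10% Pd/C, EtOAc) should give methyl 4-hydroxy-2-methoxy-6-propylbenzoate F7.
- Condensation of F7 with acid 8 through the mixed anhydride (trifluoroacetic anhydride, toluene, rt) should give the ester directly.

The fallback comes back to the route at 11 and makes step 6 unnecessary.

Further compounds
F1 | step 1 | dimethyl malonate (purchased for the fallback) | COC(=O)CC(=O)OC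
F2 | step 1 | (E)-hept-3-en-2-one (purchased for the fallback) | CCC/C=C/C(C)=O
F3 | step 1 | dimethyl 2-(2-oxoheptan-4-yl)propanedioate (racemic, not isolated) | CCCC(CC(C)=O)C(C(=O)OC)C(=O)OC
F4 | step 2 | methyl 3,5-dibromo-2,4-dihydroxy-6-propylbenzoate | CCCc1c(Br)c(O)c(Br)c(O)c1C(=O)OC
F5 | step 5 | methyl 4-(benzyloxy)-2-hydroxy-6-propylbenzoate | CCCc1cc(OCc2ccccc2)cc(O)c1C(=O)OC
F6 | step 5 | methyl 4-(benzyloxy)-2-methoxy-6-propylbenzoate | CCCc1cc(OCc2ccccc2)cc(OC)c1C(=O)OC
F7 | step 5 | methyl 4-hydroxy-2-methoxy-6-propylbenzoate | CCCc1cc(O)cc(OC)c1C(=O)OC
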